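The constants are invented; no experiment stands behind them.

A neighbour of this flask differs from it in the partner charge, so we want a reckoning that takes that charge as its argument.

substrate 0.28 M; partner 0.280 M; time 6.0 d

    substrate + partner → target, rate k1*[substrate]^0.5*[partner]^0.5 (k1 = 0.038 h⁻¹)
    partner → decomposed reagent (k2 = 0.079 h⁻¹)

* why nothing more happens at 6.0 d, or that something still does (it is still moving / all of the substrate has reacted / forward and back rates have come level / the partner has run out first)
* share of the substrate used up at 6.0 d
* target at 6.0 d, in percent of the substrate charged

- the reaction counts as stopped when no species that holds the substrate changes by six tenths of a point or more over the second half of the time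
- run time (flask): 6.0 d

We call the decomposition constant over the coupling constant the split constant σ, 2.08: the partner lost to decomposition per partner lost to coupling when partner and substrate stand equal. Let u be the square root of partner over substrate, starting at w, here 1.00. The ratio of decomposition to coupling is then σu, at the start 2.08. If that ratio held, coupling would use 32.5 % of the substrate.

But it doesn't hold: the partner falls 3.08 times as fast as the substrate at the start, so u sinks, the ratio σu sinks with it, coupling takes a growing share of the partner, and that first figure is too low.

Better, we divide the partner's rate by the substrate's so that time drops out: each substrate consumed costs one partner by coupling and σu by decomposition. The variables then separate. Call L the logarithm of substrate charged over substrate left when u reaches zero; it is the integral of 2u over one plus σu minus u squared, from zero up to w. That denominator factors as (p − u)(u + q), with p 2.48 and q 0.403, so L = [2p ln(p/(p − w)) − 2q ln((w + q)/q)]/(p + q), here 0.539.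

This assumes that u reaches zero within the run. The partner's half-life by decomposition alone is 0.366 d, and 6.0 d holds 16.4 of them, so decomposition by itself leaves 0.00115 % of the partner. We therefore expect that the partner has run out first, with conversion 41.7 %. Each substrate consumed becomes target, so the yield is 41.7 %.

The forecast says the partner has run out first, with conversion 41.6 % (40 % to 43 %) and yield 41.6 % (40 % to 43 %), holding of the partner that the half-order law “drives it to zero in finite time”.

For this flask the simulation gives the same outcome, the partner has run out first, with conversion 41.7 % and yield 41.7 %. In the flask, 0 % of the partner, the limiting reagent, remains at 6.00 d, less than the 58 % of the substrate. The same σ serves the neighbour charged with 1.1 M of partner: w becomes 1.98, L becomes 2.26, and the conversion reckoned is 89.6 %. That neighbour's simulated conversion is 89.6 %.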